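A direct plan would (rings: A, the terminal benzene-1,3,5-triol; B, the ring with two neighbouring aryloxy groups; C, the 4-aryloxy-3,5-dihydroxyphenoxy ring; D, the trihydroxyphenyl end) buy B, C and D as methyl ethers,
join them by two copper-mediated aryl ether couplings to the tris-aryl phenol A1, alkylate A1 with a halomalonate to A2, and then grow ring A from esters:
crossed Claisen and Dieckmann condensation with a 3-oxoglutarate would give diester A3, saponification and double decarboxylation the triol A4, and a boron halide would cleave the seven methyl ethers.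
Its weakest steps would be: (i) the late annulation of ring A, where the ring closure would be left to mass action against self-condensation of the keto diester and retro-Claisen loss of the malonate, on the most precious intermediate;
(ii) the groups put on only to be taken off (a benzyl ether, two ester groups), so that benzylation, hydrogenolysis, saponification and decarboxylation would add no bond of the skeleton;
(iii) the final sevenfold demethylation, which would expose an air-sensitive decaphenol with three electron-rich diaryl ethers to a large excess of a strong Lewis acid.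

Every ring of the target is a 1,2,3,5-tetraoxygenated benzene, and each ether oxygen sits on the ring carbon that lies between two oxygen-bearing carbons (C-2 of ring A, C-2 of ring B, C-4 of ring C) and on C-1 of the next ring.
That carbon is the diazo carbon of a quinone diazide (diazonium phenolate) of a 3,5-dialkoxyphenol, so the retrosynthesis cuts the three aryl C–O bonds C-2(A)–O, C-2(B)–O and C-4(C)–O, in this order.
Forward, the ring D phenol takes up ring C as a para-quinone diazide by rhodium-carbene O–H insertion; the insertion itself sets free the ring C hydroxyl, which takes up ring B as an ortho-quinone diazide, and the ring B hydroxyl so set free takes up ring A.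
Each of rings C, B and A thus turns aromatic in the very step that attaches it (order D, C, B, A); none is built from open-chain esters, so there is no late annulation.
No ester or methyl group is put on and taken off: the only protecting group is benzyl, and nine benzyl ethers and two blocking bromine atoms fall in one neutral hydrogenolysis.

Key step: step 8

Assumption: compounds 1, 4 and 10 are taken as commercial; the quinone diazides 8, 13 and 17 are drawn in the diazo ketone form of the diazonium phenolate zwitterion and would be handled in solution and in the dark.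

Step 1
Reactants: 1 3,4,5-tris(benzyloxy)benzaldehyde
Product: 3 3,4,5-tris(benzyloxy)phenol, via aryl formate 2 (not isolated)
Conditions: mCPBA (1.3 equiv), CH2Cl2, 0 °C to rt; aq. NaHCO3 wash; then K2CO3 (0.2 equiv), MeOH, rt
Reagents that add atoms: mCPBA (3-chloroperoxybenzoic acid), OOC(=O)c1cccc(Cl)c1
Why: In this Baeyer–Villiger (Dakin-type) oxidation the electron-rich tris(benzyloxy)phenyl group should migrate in preference to hydride, and base-catalysed methanolysis of the formate then frees the phenol while benzyl ethers stay inert.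

Step 2
Reactants: 4 2-nitrobenzene-1,3-diol (2-nitroresorcinol)
Product: 5 1,3-bis(benzyloxy)-2-nitrobenzene
Conditions: BnBr (2.3 equiv), K2CO3 (3 equiv), DMF, 60 °C
Reagents that add atoms: benzyl bromide, BrCc1ccccc1
Why: Williamson etherification of both acidic nitrophenol hydroxyls is exhaustive, so no selectivity question arises.

Step 3
Reactants: 5 1,3-bis(benzyloxy)-2-nitrobenzene
Product: 7 4-amino-3,5-bis(benzyloxy)phenol, via arylhydroxylamine 6 (not isolated)
Conditions: Zn dust (2.2 equiv), NH4Cl, THF/H2O, 0–10 °C; filtered and extracted; then 1 M H2SO4, 1,4-dioxane/H2O, 50 °C, Ar; NaHCO3 to pH 7; product used at once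
Reagents that add atoms: water, O
Why: Zinc in buffered water should stop at the N-arylhydroxylamine, and in the Bamberger rearrangement in dilute sulfuric acid (non-nucleophilic counter-ion) water should add to the nitrenium ion para to nitrogen, the only open activated position because both ortho positions carry benzyloxy groups.

Step 4
Reactants: 7 4-amino-3,5-bis(benzyloxy)phenol
Product: 8 4-diazo-3,5-bis(benzyloxy)cyclohexa-2,5-dien-1-one (para-quinone diazide)
Conditions: NaNO2 (1.05 equiv), 2 M HCl, THF/H2O, 0 °C; then NaHCO3 to pH 7, CH2Cl2 extraction, dark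
Reagents that add atoms: sodium nitrite, [Na+].[O-]N=O
Why: Diazotisation of a para-aminophenol followed by loss of the phenol proton is the classical entry to the neutral diazonium phenolate, which the two flanking ether oxygens should stabilise.

Step 5
Reactants: 3 3,4,5-tris(benzyloxy)phenol (3 equiv); 8 4-diazo-3,5-bis(benzyloxy)cyclohexa-2,5-dien-1-one
Product: 9 3,5-bis(benzyloxy)-4-[3,4,5-tris(benzyloxy)phenoxy]phenol
Conditions: Rh2(O2CC7H15)4 (1 mol%), 1,2-dichloroethane, 70 °C, 8 added over 4 h, Ar, dark; excess 3 recovered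
Reagents that add atoms: none
Why: Proposed new method: the dirhodium tetracarboxylate should take N2 from diazonium phenolate 8 and form a rhodium-bound 4-oxocyclohexa-2,5-dienylidene, the oxygen of 3 should add to this carbene carbon although two benzyloxy groups flank it (an oxygen nucleophile needs little room), and proton transfer from the oxonium ylide to the remote oxygen would restore the benzene ring and set the para hydroxyl free; the closest known reaction types are rhodium-carbene O–H insertion of 2-diazo-1,3-dicarbonyl compounds into phenols and metal-catalysed X–H insertions of quinone diazides, and the threefold excess of cheap 3 is used because product 9 carries an equally unhindered hydroxyl.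

Step 6
Reactants: 10 2-nitrobenzene-1,3,5-triol (2-nitrophloroglucinol)
Product: 11 3,5-bis(benzyloxy)-2-nitrophenol
Conditions: BnBr (2.05 equiv), K2CO3 (2.2 equiv), DMF, rt
Reagents that add atoms: benzyl bromide, BrCc1ccccc1
Why: This Williamson etherification should stop at the dibenzyl ether because the last hydroxyl is hydrogen-bonded to the ortho nitro group and its phenoxide is the least nucleophilic, as in the selective dialkylation of 2,4,6-trihydroxyacetophenone.

Step 7
Reactants: 11 3,5-bis(benzyloxy)-2-nitrophenol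
Product: 13 6-diazo-3,5-bis(benzyloxy)cyclohexa-2,4-dien-1-one (ortho-quinone diazide), via aminophenol 12 (not isolated)
Conditions: Na2S2O4 (4 equiv), THF/H2O, 45 °C, Ar; then 2 M HCl, NaNO2 (1.05 equiv), 0 °C; NaHCO3 to pH 7, CH2Cl2 extraction, dark
Reagents that add atoms: sodium nitrite, [Na+].[O-]N=O
Why: Dithionite reduces the nitro group without touching benzyl ethers, and diazotisation of the air-sensitive ortho-aminophenol in the same pot with neutralisation is the classical preparation of an ortho-quinone diazide.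

Step 8
Reactants: 9 3,5-bis(benzyloxy)-4-[3,4,5-tris(benzyloxy)phenoxy]phenol; 13 6-diazo-3,5-bis(benzyloxy)cyclohexa-2,4-dien-1-one (1.1 equiv)
Product: 14 3,5-bis(benzyloxy)-2-{3,5-bis(benzyloxy)-4-[3,4,5-tris(benzyloxy)phenoxy]phenoxy}phenol
Conditions: Rh2(O2CC7H15)4 (1 mol%), 1,2-dichloroethane, 70 °C, 13 added over 4 h, Ar, dark
Reagents that add atoms: none
Why: Proposed new method: the dirhodium tetracarboxylate should take N2 from diazonium phenolate 13 and give a rhodium-bound 6-oxocyclohexa-2,4-dienylidene whose carbene carbon, the future C-2 of ring B, is strongly electrophilic because ether formation restores the benzene ring. The unhindered oxygen of 9 should add to it, and proton transfer from the oxonium ylide to the neighbouring carbonyl oxygen would give the 2-aryloxyphenol, so that one step makes the C–O bond at the carbon flanked by two oxygen-bearing carbons and sets free the one hydroxyl that step 11 needs. The closest known reaction types are the rhodium-carbene O–H insertion of 2-diazo-1,3-dicarbonyl compounds into alcohols and phenols and the metal-catalysed X–H insertions and C–H arylations with quinone diazides. No ring is closed and no stereocentre is formed. The step needs O–H insertion to win over C-arylation or azo coupling at the electron-rich rings and over Wolff ring contraction of the ortho-quinoid carbene, which the metal-bound carbene, the neutral aprotic medium and the slow addition of 13 should secure. It also needs a single insertion, and here the hydroxyl of 9 has two free ortho positions while that of 14 is flanked by, and hydrogen-bonded to, an aryloxy group.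

Step 9
Reactants: 11 3,5-bis(benzyloxy)-2-nitrophenol
Product: 15 3,5-bis(benzyloxy)-4,6-dibromo-2-nitrophenol
Conditions: NBS (2.1 equiv), MeCN, 0 °C to rt, dark
Reagents that add atoms: N-bromosuccinimide, BrN1C(=O)CCC1=O
Why: Electrophilic aromatic bromination should fill the two remaining ring positions, each ortho or para to three oxygen donors, so exhaustive bromination is regiochemically unambiguous; the bromine next to the hydroxyl is a traceless block for step 11.

Step 10
Reactants: 15 3,5-bis(benzyloxy)-4,6-dibromo-2-nitrophenol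
Product: 17 3,5-bis(benzyloxy)-2,4-dibromo-6-diazocyclohexa-2,4-dien-1-one, via dibromoaminophenol 16 (not isolated)
Conditions: Na2S2O4 (4 equiv), THF/H2O, 45 °C, Ar; then 2 M HCl, NaNO2 (1.05 equiv), 0 °C; NaHCO3 to pH 7, CH2Cl2 extraction, dark
Reagents that add atoms: sodium nitrite, [Na+].[O-]N=O
Why: Nitro reduction with dithionite and diazotisation of the ortho-aminophenol proceed as in step 7, and aryl bromides survive both reagents.

Step 11
Reactants: 14 3,5-bis(benzyloxy)-2-{3,5-bis(benzyloxy)-4-[3,4,5-tris(benzyloxy)phenoxy]phenoxy}phenol; 17 3,5-bis(benzyloxy)-2,4-dibromo-6-diazocyclohexa-2,4-dien-1-one (1.5 equiv)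
Product: 18 3,5-bis(benzyloxy)-2,4-dibromo-6-{3,5-bis(benzyloxy)-2-[3,5-bis(benzyloxy)-4-(3,4,5-tris(benzyloxy)phenoxy)phenoxy]phenoxy}phenol
Conditions: Rh2(O2CC7H15)4 (2 mol%), 1,2-dichloroethane, 80 °C, 17 added over 6 h, Ar, dark
Reagents that add atoms: none
Why: Proposed new method: the same rhodium-carbene O–H insertion as in step 8 (closest known reaction types as given there), now into the aryloxy-flanked hydroxyl of 14; the bromine atoms make the carbene from 17 more electrophilic, and the bromine next to the carbonyl oxygen leaves the new hydroxyl of 18 flanked on both sides, so it should not take up a second carbene as an unblocked ring A would (its hydroxyl would match that of 14 in hindrance), and 17 can be used in excess.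

Step 12
Reactants: 18 3,5-bis(benzyloxy)-2,4-dibromo-6-{3,5-bis(benzyloxy)-2-[3,5-bis(benzyloxy)-4-(3,4,5-tris(benzyloxy)phenoxy)phenoxy]phenoxy}phenol
Product: 19 2-{2-[3,5-dihydroxy-4-(3,4,5-trihydroxyphenoxy)phenoxy]-3,5-dihydroxyphenoxy}benzene-1,3,5-triol (target, achiral)
Conditions: H2 (1 atm), 10% Pd/C, NaOAc (2.5 equiv), THF/MeOH, rt; filtered under Ar
Reagents that add atoms: none
Why: Palladium-catalysed hydrogenolysis should cleave the nine benzylic C–O bonds and the two aryl C–Br bonds (acetate buffers the HBr) while diaryl ethers are inert, and the neutral reducing medium protects the oxidation-prone trihydroxyphenyl ring.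

Compound list
1 | 3,4,5-tris(benzyloxy)benzaldehyde | O=Cc1cc(OCc2ccccc2)c(OCc2ccccc2)c(OCc2ccccc2)c1 | starting material
2 | 3,4,5-tris(benzyloxy)phenyl formate (not isolated) | O=COc1cc(OCc2ccccc2)c(OCc2ccccc2)c(OCc2ccccc2)c1 | intermediate
3 | 3,4,5-tris(benzyloxy)phenol | Oc1cc(OCc2ccccc2)c(OCc2ccccc2)c(OCc2ccccc2)c1 | intermediate
4 | 2-nitrobenzene-1,3-diol | Oc1cccc(O)c1[N+](=O)[O-] | starting material
5 | 1,3-bis(benzyloxy)-2-nitrobenzene | [O-][N+](=O)c1c(OCc2ccccc2)cccc1OCc1ccccc1 | intermediate
6 | N-[2,6-bis(benzyloxy)phenyl]hydroxylamine (not isolated) | ONc1c(OCc2ccccc2)cccc1OCc1ccccc1 | intermediate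
7 | 4-amino-3,5-bis(benzyloxy)phenol | Nc1c(OCc2ccccc2)cc(O)cc1OCc1ccccc1 | intermediate
8 | 4-diazo-3,5-bis(benzyloxy)cyclohexa-2,5-dien-1-one | O=C1C=C(OCc2ccccc2)C(=[N+]=[N-])C(OCc2ccccc2)=C1 | intermediate
9 | 3,5-bis(benzyloxy)-4-[3,4,5-tris(benzyloxy)phenoxy]phenol | Oc1cc(OCc2ccccc2)c(Oc2cc(OCc3ccccc3)c(OCc3ccccc3)c(OCc3ccccc3)c2)c(OCc2ccccc2)c1 | intermediate
10 | 2-nitrobenzene-1,3,5-triol | Oc1cc(O)c([N+](=O)[O-])c(O)c1 | starting material
11 | 3,5-bis(benzyloxy)-2-nitrophenol | Oc1cc(OCc2ccccc2)cc(OCc2ccccc2)c1[N+](=O)[O-] | intermediate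
12 | 2-amino-3,5-bis(benzyloxy)phenol (not isolated) | Nc1c(O)cc(OCc2ccccc2)cc1OCc1ccccc1 | intermediate
13 | 6-diazo-3,5-bis(benzyloxy)cyclohexa-2,4-dien-1-one | O=C1C=C(OCc2ccccc2)C=C(OCc2ccccc2)C1=[N+]=[N-] | intermediate
14 | 3,5-bis(benzyloxy)-2-{3,5-bis(benzyloxy)-4-[3,4,5-tris(benzyloxy)phenoxy]phenoxy}phenol | Oc1cc(OCc2ccccc2)cc(OCc2ccccc2)c1Oc1cc(OCc2ccccc2)c(Oc2cc(OCc3ccccc3)c(OCc3ccccc3)c(OCc3ccccc3)c2)c(OCc2ccccc2)c1 | intermediate
15 | 3,5-bis(benzyloxy)-4,6-dibromo-2-nitrophenol | Oc1c(Br)c(OCc2ccccc2)c(Br)c(OCc2ccccc2)c1[N+](=O)[O-] | intermediate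
16 | 2-amino-3,5-bis(benzyloxy)-4,6-dibromophenol (not isolated) | Nc1c(O)c(Br)c(OCc2ccccc2)c(Br)c1OCc1ccccc1 | intermediate
17 | 3,5-bis(benzyloxy)-2,4-dibromo-6-diazocyclohexa-2,4-dien-1-one | O=C1C(Br)=C(OCc2ccccc2)C(Br)=C(OCc2ccccc2)C1=[N+]=[N-] | intermediate
18 | 3,5-bis(benzyloxy)-2,4-dibromo-6-{3,5-bis(benzyloxy)-2-[3,5-bis(benzyloxy)-4-(3,4,5-tris(benzyloxy)phenoxy)phenoxy]phenoxy}phenol | Oc1c(Br)c(OCc2ccccc2)c(Br)c(OCc2ccccc2)c1Oc1cc(OCc2ccccc2)cc(OCc2ccccc2)c1Oc1cc(OCc2ccccc2)c(Oc2cc(OCc3ccccc3)c(OCc3ccccc3)c(OCc3ccccc3)c2)c(OCc2ccccc2)c1 | intermediate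
19 | 2-{2-[3,5-dihydroxy-4-(3,4,5-trihydroxyphenoxy)phenoxy]-3,5-dihydroxyphenoxy}benzene-1,3,5-triol (achiral) | Oc1cc(O)c(Oc2cc(O)cc(O)c2Oc2cc(O)c(Oc3cc(O)c(O)c(O)c3)c(O)c2)c(O)c1 | target

Total step count: 12. Longest linear sequence: 7 steps (2, 3, 4, 5, 8, 11, 12).

Steps most likely to fail

Step 11. The hindered, hydrogen-bonded hydroxyl of 14 may attack the carbene too slowly, so that carbene dimerisation or azo coupling of the electron-poor diazide at the electron-rich ring B takes over. The fallback sets out from phenol 14 and comes back at target 19. A copper-catalysed Ullmann coupling (CuI, picolinic acid, K3PO4, DMSO, 110 °C) would join 14 with 1,3,5-tris(benzyloxy)-2-iodobenzene F7, made from commercial 1,3,5-tris(benzyloxy)benzene and N-iodosuccinimide. This would give 1,3,5-tris(benzyloxy)-2-{3,5-bis(benzyloxy)-2-[3,5-bis(benzyloxy)-4-(3,4,5-tris(benzyloxy)phenoxy)phenoxy]phenoxy}benzene F8, and hydrogenolysis as in step 12 would give 19.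

Step 5. Loss of dinitrogen at the diazo carbon flanked by two benzyloxy groups may be slow, and C-arylation of the ring of 3 or a second insertion into 9 may compete. The fallback sets out from diazide 8 and comes back at phenol 9. Warming 8 with KI in dilute H2SO4 (iodo-dediazoniation) would give 3,5-bis(benzyloxy)-4-iodophenol F1. Chloromethyl methyl ether and iPr2NEt would give 1,3-bis(benzyloxy)-2-iodo-5-(methoxymethoxy)benzene F2. Ullmann coupling of F2 with phenol 3 (CuI, picolinic acid, K3PO4, DMSO, 100 °C) would give 5-[2,6-bis(benzyloxy)-4-(methoxymethoxy)phenoxy]-1,2,3-tris(benzyloxy)benzene F3, and HCl in methanol would remove the methoxymethyl group to return 9.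

Step 8. Wolff ring contraction of the ortho-quinoid carbene, azo coupling, or a second insertion into the product may erode the yield. The fallback sets out from diazide 13 and comes back at phenol 14. KI in dilute H2SO4 would give 3,5-bis(benzyloxy)-2-iodophenol F4. Chloromethyl methyl ether and iPr2NEt would give 1,5-bis(benzyloxy)-2-iodo-3-(methoxymethoxy)benzene F5. Ullmann coupling of F5 with phenol 9 under the same copper conditions would give 1,5-bis(benzyloxy)-2-{3,5-bis(benzyloxy)-4-[3,4,5-tris(benzyloxy)phenoxy]phenoxy}-3-(methoxymethoxy)benzene F6, and HCl in methanol would return 14.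

Further compounds
F1 | step 5 | 3,5-bis(benzyloxy)-4-iodophenol | Oc1cc(OCc2ccccc2)c(I)c(OCc2ccccc2)c1
F2 | step 5 | 1,3-bis(benzyloxy)-2-iodo-5-(methoxymethoxy)benzene | COCOc1cc(OCc2ccccc2)c(I)c(OCc2ccccc2)c1
F3 | step 5 | 5-[2,6-bis(benzyloxy)-4-(methoxymethoxy)phenoxy]-1,2,3-tris(benzyloxy)benzene | COCOc1cc(OCc2ccccc2)c(Oc2cc(OCc3ccccc3)c(OCc3ccccc3)c(OCc3ccccc3)c2)c(OCc2ccccc2)c1
F4 | step 8 | 3,5-bis(benzyloxy)-2-iodophenol | Oc1cc(OCc2ccccc2)cc(OCc2ccccc2)c1I
F5 | step 8 | 1,5-bis(benzyloxy)-2-iodo-3-(methoxymethoxy)benzene | COCOc1cc(OCc2ccccc2)cc(OCc2ccccc2)c1I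
F6 | step 8 | 1,5-bis(benzyloxy)-2-{3,5-bis(benzyloxy)-4-[3,4,5-tris(benzyloxy)phenoxy]phenoxy}-3-(methoxymethoxy)benzene | COCOc1cc(OCc2ccccc2)cc(OCc2ccccc2)c1Oc1cc(OCc2ccccc2)c(Oc2cc(OCc3ccccc3)c(OCc3ccccc3)c(OCc3ccccc3)c2)c(OCc2ccccc2)c1
F7 | step 11 | 1,3,5-tris(benzyloxy)-2-iodobenzene | Ic1c(OCc2ccccc2)cc(OCc2ccccc2)cc1OCc1ccccc1
F8 | step 11 | 1,3,5-tris(benzyloxy)-2-{3,5-bis(benzyloxy)-2-[3,5-bis(benzyloxy)-4-(3,4,5-tris(benzyloxy)phenoxy)phenoxy]phenoxy}benzene | C(c1ccccc1)Oc1cc(OCc2ccccc2)c(Oc2cc(OCc3ccccc3)cc(OCc3ccccc3)c2Oc2cc(OCc3ccccc3)c(Oc3cc(OCc4ccccc4)c(OCc4ccccc4)c(OCc4ccccc4)c3)c(OCc3ccccc3)c2)c(OCc2ccccc2)c1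
A1 | direct plan | 3,5-dimethoxy-2-[3,5-dimethoxy-4-(3,4,5-trimethoxyphenoxy)phenoxy]phenol | COc1cc(OC)c(Oc2cc(OC)c(Oc3cc(OC)c(OC)c(OC)c3)c(OC)c2)c(O)c1
A2 | direct plan | diethyl 2-{3,5-dimethoxy-2-[3,5-dimethoxy-4-(3,4,5-trimethoxyphenoxy)phenoxy]phenoxy}propanedioate | CCOC(=O)C(Oc1cc(OC)cc(OC)c1Oc1cc(OC)c(Oc2cc(OC)c(OC)c(OC)c2)c(OC)c1)C(=O)OCC
A3 | direct plan | diethyl 5-{3,5-dimethoxy-2-[3,5-dimethoxy-4-(3,4,5-trimethoxyphenoxy)phenoxy]phenoxy}-2,4,6-trihydroxybenzene-1,3-dicarboxylate | CCOC(=O)c1c(O)c(C(=O)OCC)c(O)c(Oc2cc(OC)cc(OC)c2Oc2cc(OC)c(Oc3cc(OC)c(OC)c(OC)c3)c(OC)c2)c1O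
A4 | direct plan | 2-{3,5-dimethoxy-2-[3,5-dimethoxy-4-(3,4,5-trimethoxyphenoxy)phenoxy]phenoxy}benzene-1,3,5-triol | Oc1cc(O)c(Oc2cc(OC)cc(OC)c2Oc2cc(OC)c(Oc3cc(OC)c(OC)c(OC)c3)c(OC)c2)c(O)c1
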